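## The problem

The target is a 3,3''-linked biflavanone. Two 2-(4-methoxyphenyl)chroman-4-ones are joined through the C3–C3'' bond, so the four stereocentres C2, C3, C3'' and C2'' are contiguous and the ketones C4 and C4'' flank a crowded central bond. Unit 1 (5,7-dihydroxy) is 2,3-trans, (2S,3R); unit 2 (5''-hydroxy-7''-methoxy) is 2'',3''-cis, (2''S,3''S). The trans pair is the thermodynamic arrangement and can be reached by equilibrating C3 once C2 is fixed. The cis pair is a kinetic arrangement that needs syn delivery of two hydrogens and does not survive base. All four centres are labile: C3 and C3'' epimerise through the enols of C4 and C4'', and C2 and C2'' are lost by retro-oxa-Michael ring opening, most easily in 5-hydroxyflavanones. The free phloroglucinol ring of unit 1 is also sensitive to oxidants and strong Lewis acids. The stereocentres must therefore be made in the last steps, trans unit first and cis unit last, with nothing basic afterwards. The feature that opens the route is ring A of unit 1: C4a carries the C4 ketone and is flanked by the oxygen-bearing C5 and C8a, with a third oxygen at C7. This is an acylphloroglucinol, the folded form of a 3,5,7-triketo ester, so closing the C4a–C5 bond by Claisen condensation delivers the ring with both hydroxyls free.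

## Retrosynthesis

**21 from 20.** Only the O5''–benzyl bond is cut. A benzyl ether is the one phenol protecting group that leaves under neutral conditions; acid, Lewis acid or base would each endanger the cis centre C3''. The forward step is a hydrogenolysis that must leave the ketones and the benzylic C2–O1 bonds alone.

**20 from 19.** The C–H bonds at C2'' and C3'' are removed, which turns unit 2 into a flavone. Closing unit 2 by oxa-Michael addition instead would equilibrate to trans. Here the cis relation follows from the mechanism, because both hydrogens arrive on one face, and unit 2 can pass through every basic step as a flat, achiral chromone. 19 has two stereocentres fewer. The forward step must saturate a tetrasubstituted, donor-substituted double bond from the face that gives (2''S,3''S), stop at the ketone and use no base.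

**19 from 18.** The O1–C2 bond of unit 1 is cut, giving the 2',4',6'-trihydroxychalcone 18, which has no stereocentre. Its two ortho hydroxyls are equivalent, so there is no regiochemical question. Cutting C2–C3 instead would need a protected salicyl ketone and would give up the free phloroglucinol. The forward conjugate addition must set C2 as S under catalyst control, and C3 must settle trans.

**18 from 17 (key disconnection).** The C4a–C5 bond of ring A of unit 1 is cut, unfolding the acylphloroglucinol into the 3,5,7-triketo ester 17. The neighbouring cut C4–C4a (acylation of phloroglucinol 1) is equally regioselective because 1 is symmetric. It would, however, need a strong Lewis acid, which would strip the peri benzyl ether of unit 2 and close the chalcone to the racemic flavanone in the same flask. The Claisen route uses a mild magnesium alkoxide and hands over the open chalcone with all three hydroxyls free. 17 holds no stereocentre. The forward reaction has to prefer the Claisen mode over the aldol mode, pyrone formation and conjugate addition.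

**17 from 11 and 15.** The C6–C7 bond is cut: the terminal carbanion of trianion 16, made from methyl 3,5-dioxohexanoate 15, is acylated by methyl ester 11. This is the most convergent cut, since 15 brings in the whole triketide chain as one unit. 11 has no alpha or gamma hydrogen, so the polyanion cannot enolise it. The forward step asks for 1,2-attack on a hindered, conjugated ester in the presence of the chromone.

**11 from 6 and 7.** The acrylate C=C bond (the later C2–C3 of unit 1) is cut by a Perkin condensation of flavone-3-acetic acid 6 with 4-methoxybenzaldehyde 7, giving acid 9 through its diacetate 8. One methylation then installs the ester and the 7''-O-methyl group (10), because the chelated 5''-hydroxyl does not react; benzylation of that hydroxyl gives 11. A cross-coupling at C3'' of a 3-haloflavone would make the hindered bond late; the condensation keeps it intact from the start.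

**6 from 3 and 4; 3 from 1 and 2.** The pyranone of unit 2 is cut at O1''–C2'' and C2''–C3'' (Allan–Robinson synthesis from ketone 3 and 4-methoxybenzoic anhydride 4, through 5). Ketone 3 is cut at C4''–C4a'' (Friedel–Crafts acylation of 1 with methyl 4-chloro-4-oxobutanoate 2). The crowded C3–C3'' bond of the target is never formed: it is the C2–C3 bond of the succinyl chain of 2. The symmetry of 1 removes any regiochemical question, and the methyl group is added later, when chelation tells the two phenols apart.

**15 from 12 and 13.** The C4–C5 bond of 15 is cut: dianion 14 of methyl acetoacetate 12 is acylated at its terminal carbon by N-methoxy-N-methylacetamide 13.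

## Roads not taken

**Alternative 1:** Ring C of unit 1 is cut at O1–C2 and C3–C4. In the forward sense a Lewis acid ionises the salicylaldehyde acetal A1 to an alpha-methoxy ortho-quinone methide, which is trapped in a hetero-Diels–Alder reaction by the (E)-styryl group of the preformed cis-flavanone A2 to give the 4-methoxyflavan A3.
- Merits: two bonds and ring C form in one step, the E geometry is carried into the 2,3-trans relation, polarity fixes the regiochemistry, and the route is convergent.
- Weak points: A2 must already hold the kinetic cis pair, with C3'' alpha to a ketone, and must survive a Lewis acid. The face of the alkene is chosen only by the adjacent C3''. C4 arrives as a methyl ether at the alcohol oxidation level, so A3 needs hydrolysis and a benzylic oxidation beside three electron-rich rings, then three debenzylations.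
- Comparison: for the relative configuration of unit 1 the cycloaddition is at least as good as the equilibration in step 9, and it needs no chiral catalyst if A2 is enantiopure. Against this, the chosen plan forms no stereocentre before step 9, needs no oxidation-state correction at C4 and no protecting group on unit 1, and does not push the cis problem into a separate synthesis of A2.

**Alternative 2:** Ring A of unit 2 is cut at C8''–C8a'' and C4a''–C5''. Forward, diene A5 adds to the bromo-enone of dihydropyranone A4; the bromide and the acetal methoxy group are then eliminated and the new ring aromatises to A6.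
- Merits: the 5''-hydroxy-7''-methoxy pattern is written into the diene, so the two phenols need not be told apart, and the 5''-hydroxyl arrives free.
- Weak points: A4 carries all four stereocentres on a non-aromatic dihydropyranone with C3'' alpha to the enone carbonyl, and making it is harder than the original problem. The eliminations need heat or base, which threatens the cis centre. Unit 1 must carry two benzyl ethers.
- Comparison: both roads build an A ring late from a non-aromatic precursor. This one does so when every stereocentre is already present; the chosen plan does so when none is. Alternative 2 is better on the placement of the O-methyl group, which is beyond doubt there, whereas the chosen plan relies on chelation of the 5''-hydroxyl in step 4.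

**Alternative 3:** The O1''–C8a'' bond is cut. Forward, the C2'' alkoxide of the syn-aldol adduct A7 displaces the ortho fluoride, which is activated by the ortho acyl group, and closes the ring to A8 without touching C2'' or C3''.
- Merits: the cis pair comes from a syn-aldol reaction, an acyclic stereocontrol that is well understood, and is then locked by ring closure.
- Weak points: A7 is a beta-hydroxy ketone with C3'' alpha to the carbonyl, so the base needed for ring closure invites retro-aldol cleavage and epimerisation. Making A7 needs a defined enolate next to unit 1, whose own C3–H and O1 invite elimination. Three benzyl groups must be removed, and stereocentres are carried through a longer sequence.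
- Comparison: in control of the cis pair this road is better founded than step 10 of the chosen plan, which is its admitted weak point. The chosen plan sets against it that syn addition guarantees cis by mechanism, that the route is shorter, that the intermediates are achiral and robust until three steps from the end, and that unit 1 needs no protecting group.

Key step: step 8

Assumption: the sense of induction of the cinchona thiourea (step 9) and of the iridium ligand (step 10) cannot be derived from the structure alone; the thiourea pseudoenantiomer and the ligand enantiomer that give the configurations drawn are each assigned by a first run.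

## Route

Step 1
Reactants: 1 phloroglucinol; 2 methyl 4-chloro-4-oxobutanoate
Product: 3 methyl 4-oxo-4-(2,4,6-trihydroxyphenyl)butanoate
Conditions: AlCl3 (4 equiv), PhNO2–CH2Cl2, 0 °C → 40 °C; aq. HCl
Reagents that add atoms: none
Why: Friedel–Crafts acylation of a threefold symmetric triphenol gives one regioisomer, and the chelated, deactivated product should resist a second acylation. The methyl ester is expected to survive AlCl3 at this temperature.

Step 2
Reactants: 3 methyl 4-oxo-4-(2,4,6-trihydroxyphenyl)butanoate; 4 4-methoxybenzoic anhydride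
Product: 6 2-[5,7-dihydroxy-2-(4-methoxyphenyl)-4-oxo-4H-chromen-3-yl]acetic acid, via bis-aroyl flavone ester 5 (not isolated)
Conditions: sodium 4-methoxybenzoate, neat, 175 °C; then KOH, EtOH–H2O, reflux; HCl
Reagents that add atoms: water (as hydroxide), O
Why: Allan–Robinson flavone synthesis: O-aroylation, acyl transfer to the ketone alpha-carbon and cyclodehydration give the 3-substituted flavone, since the alpha-CH2 next to the ketone is more acidic than the one next to the ester. The alkaline work-up removes the 5,7-O-aroyl groups and saponifies the ester.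

Step 3
Reactants: 6 2-[5,7-dihydroxy-2-(4-methoxyphenyl)-4-oxo-4H-chromen-3-yl]acetic acid; 7 4-methoxybenzaldehyde
Product: 9 (E)-2-[5,7-dihydroxy-2-(4-methoxyphenyl)-4-oxo-4H-chromen-3-yl]-3-(4-methoxyphenyl)prop-2-enoic acid, via diacetate 8 (not isolated)
Conditions: Ac2O, Et3N, 110 °C; then K2CO3, CH3OH–H2O, rt; HCl
Reagents that add atoms: none
Why: Perkin condensation of an arylacetic-type acid: the mixed-anhydride enolate is stabilised by the 2-arylchromone pi-system, and elimination should give the (E)-acid with carboxyl trans to the beta-aryl group. The phenol acetates formed in passing are cleaved in the work-up.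

Step 4
Reactants: 9 (E)-2-[5,7-dihydroxy-2-(4-methoxyphenyl)-4-oxo-4H-chromen-3-yl]-3-(4-methoxyphenyl)prop-2-enoic acid
Product: 10 methyl (E)-2-[5-hydroxy-7-methoxy-2-(4-methoxyphenyl)-4-oxo-4H-chromen-3-yl]-3-(4-methoxyphenyl)prop-2-enoate
Conditions: CH3I (2.3 equiv), K2CO3, acetone, reflux
Reagents that add atoms: iodomethane, CI
Why: Williamson alkylation of the carboxylate and the acidic 7-hydroxyl. The 5-hydroxyl is hydrogen-bonded to the C4 carbonyl and should not be methylated under these mild conditions.

Step 5
Reactants: 10 methyl (E)-2-[5-hydroxy-7-methoxy-2-(4-methoxyphenyl)-4-oxo-4H-chromen-3-yl]-3-(4-methoxyphenyl)prop-2-enoate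
Product: 11 methyl (E)-2-[5-(benzyloxy)-7-methoxy-2-(4-methoxyphenyl)-4-oxo-4H-chromen-3-yl]-3-(4-methoxyphenyl)prop-2-enoate
Conditions: BnBr, K2CO3, DMF, 70 °C
Reagents that add atoms: benzyl bromide, BrCc1ccccc1
Why: Williamson benzylation of the chelated 5-hydroxyl, which needs the more forcing dipolar aprotic conditions. The acrylate and the chromone are inert to carbonate.

Step 6
Reactants: 12 methyl acetoacetate; 13 N-methoxy-N-methylacetamide
Product: 15 methyl 3,5-dioxohexanoate, via dianion 14 (not isolated)
Conditions: NaH, THF, 0 °C; n-BuLi, 0 °C; then 13, 0 °C → rt; aq. HCl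
Reagents that add atoms: none
Why: Acylation of an acetoacetate dianion at its terminal carbon. The chelated tetrahedral adduct of the N-methoxy-N-methylamide persists until work-up, so neither over-addition nor proton quench by the product should occur.

Step 7
Reactants: 15 methyl 3,5-dioxohexanoate; 11 methyl (E)-2-[5-(benzyloxy)-7-methoxy-2-(4-methoxyphenyl)-4-oxo-4H-chromen-3-yl]-3-(4-methoxyphenyl)prop-2-enoate
Product: 17 methyl (8E)-8-[5-(benzyloxy)-7-methoxy-2-(4-methoxyphenyl)-4-oxo-4H-chromen-3-yl]-9-(4-methoxyphenyl)-3,5,7-trioxonon-8-enoate, via trianion 16 (not isolated)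
Conditions: LiN(i-Pr)2 (3.1 equiv per 15), THF, 0 °C; then 11 (0.5 equiv), 0 °C → rt; cold aq. HCl
Reagents that add atoms: none
Why: Claisen-type acylation of the terminal, least stabilised carbanion of a 3,5-dioxo ester trianion by a non-enolisable ester, a known entry to 3,5,7-triketo esters that also accepts cinnamates. The excess trianion absorbs the acidic proton of the product, and the chromone, a vinylogous ester, is a poor electrophile.

Step 8
Reactants: 17 methyl (8E)-8-[5-(benzyloxy)-7-methoxy-2-(4-methoxyphenyl)-4-oxo-4H-chromen-3-yl]-9-(4-methoxyphenyl)-3,5,7-trioxonon-8-enoate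
Product: 18 (E)-2-[5-(benzyloxy)-7-methoxy-2-(4-methoxyphenyl)-4-oxo-4H-chromen-3-yl]-3-(4-methoxyphenyl)-1-(2,4,6-trihydroxyphenyl)prop-2-en-1-one
Conditions: Mg(OCH3)2 (6 equiv), CH3OH, rt → 50 °C; cold 1 M HCl, 0 °C
Reagents that add atoms: none
Why: Mg(OCH3)2 converts 17 into a chelated magnesium polyenolate in which C6, the carbon between the enone carbonyl C7 and the C5 ketone, attacks the ester carbonyl C1; methoxide leaves and the resulting 2-acylcyclohexane-1,3,5-trione enolises at once to the acylphloroglucinol. The closest known reaction is the magnesium alkoxide-mediated Claisen-mode cyclisation of 3,5,7-triketo esters to acylphloroglucinols, including a 7-styryl case that gives a 2',4',6'-trihydroxychalcone. The one ring formed, ring A of unit 1, closes in a 6-exo-trig mode through the C4a–C5 bond (C6–C1 of the chain). No stereocentre is formed and the substrate holds none, so the base has nothing to erase. The step needs Claisen-mode selectivity over the aldol mode (C2 on C7, leading to a resorcylate), over O-cyclisation to a pyrone and over conjugate addition of C4 to C9. The magnesium chelate holds the 3,5-dicarbonyl unit and the ester together and favours C-acylation, C7 is a cross-conjugated, alpha-branched enone carbonyl shielded by the chromone, and C9 is deactivated by its 4-methoxyphenyl group. The chromone and the benzyl ether should be inert to methoxide at this temperature, and the cold acidic work-up is meant to keep the chalcone open for step 9.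

Step 9
Reactants: 18 (E)-2-[5-(benzyloxy)-7-methoxy-2-(4-methoxyphenyl)-4-oxo-4H-chromen-3-yl]-3-(4-methoxyphenyl)-1-(2,4,6-trihydroxyphenyl)prop-2-en-1-one
Product: 19 (2S,3R)-3-[5-(benzyloxy)-7-methoxy-2-(4-methoxyphenyl)-4-oxo-4H-chromen-3-yl]-5,7-dihydroxy-2-(4-methoxyphenyl)-2,3-dihydro-4H-chromen-4-one
Conditions: N-[3,5-bis(trifluoromethyl)phenyl]thiourea of 9-amino-9-deoxy-epi-quinine or 9-amino-9-deoxy-epi-quinidine (10 mol%, whichever leads to the 2S series), toluene–CH2Cl2, −20 °C → rt
Reagents that add atoms: none
Why: Asymmetric intramolecular oxa-Michael addition of a 2'-hydroxychalcone: the quinuclidine deprotonates one of the two equivalent ortho hydroxyls while the thiourea binds the carbonyl, so the phenoxide adds to one face of C2 and sets it as S. The C3 epimers should converge on the trans (2S,3R) isomer under the amine, because C3–H is acidified by C4=O and the adjacent chromone double bond and the diequatorial arrangement is favoured.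

Step 10
Reactants: 19 (2S,3R)-3-[5-(benzyloxy)-7-methoxy-2-(4-methoxyphenyl)-4-oxo-4H-chromen-3-yl]-5,7-dihydroxy-2-(4-methoxyphenyl)-2,3-dihydro-4H-chromen-4-one
Product: 20 (2S,3R)-3-[(2S,3S)-5-(benzyloxy)-7-methoxy-2-(4-methoxyphenyl)-4-oxo-3,4-dihydro-2H-chromen-3-yl]-5,7-dihydroxy-2-(4-methoxyphenyl)-2,3-dihydro-4H-chromen-4-one
Conditions: [Ir(cod)(L)][B(3,5-(CF3)2C6H3)4] (5 mol%), L = the 4-tert-butyl-2-[2-(diphenylphosphanyl)phenyl]-4,5-dihydro-1,3-oxazole enantiomer that delivers (2''S,3''S), H2 (50 bar), CH2Cl2, rt
Reagents that add atoms: none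
Why: Proposed new method: a cationic iridium P,N complex is expected to activate H2 and, with C4''=O as a weak anchor, pass both hydrogens to one face of the tetrasubstituted C2''=C3'' bond without an enolate intermediate, so that syn addition fixes the 2'',3''-cis relation and the ligand selects the face that gives (2''S,3''S). The non-basic medium should leave both ketones, the benzyl ether and the epimerisable centres untouched. The closest known reactions are the iridium P,N-catalysed asymmetric hydrogenation of tetrasubstituted alkenes and of enones, and the asymmetric hydrogenation of 2-substituted chromones and flavones with chiral ruthenium carbene and rhodium phosphine catalysts.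

Step 11
Reactants: 20 (2S,3R)-3-[(2S,3S)-5-(benzyloxy)-7-methoxy-2-(4-methoxyphenyl)-4-oxo-3,4-dihydro-2H-chromen-3-yl]-5,7-dihydroxy-2-(4-methoxyphenyl)-2,3-dihydro-4H-chromen-4-one
Product: 21 (2S,3R)-5,7-dihydroxy-3-[(2S,3S)-5-hydroxy-7-methoxy-2-(4-methoxyphenyl)-4-oxo-3,4-dihydro-2H-chromen-3-yl]-2-(4-methoxyphenyl)-2,3-dihydro-4H-chromen-4-one
Conditions: H2 (1 atm), Pd/C (10%), EtOAc, rt
Reagents that add atoms: none
Why: Hydrogenolysis of an aryl benzyl ether over palladium under neutral conditions. The chelated ketones, the benzylic C2–O bonds of the chromanones and the base-sensitive cis centre C3'' are expected to be untouched at ambient pressure.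

## Compound list

1 | phloroglucinol (benzene-1,3,5-triol) | Oc1cc(O)cc(O)c1 | starting material
2 | methyl 4-chloro-4-oxobutanoate | COC(=O)CCC(Cl)=O | starting material
3 | methyl 4-oxo-4-(2,4,6-trihydroxyphenyl)butanoate | COC(=O)CCC(=O)c1c(O)cc(O)cc1O | intermediate
4 | 4-methoxybenzoic anhydride | COc1ccc(cc1)C(=O)OC(=O)c1ccc(OC)cc1 | starting material
5 | methyl 2-{5,7-bis[(4-methoxybenzoyl)oxy]-2-(4-methoxyphenyl)-4-oxo-4H-chromen-3-yl}acetate | COC(=O)Cc1c(-c2ccc(OC)cc2)oc2cc(OC(=O)c3ccc(OC)cc3)cc(OC(=O)c3ccc(OC)cc3)c2c1=O | intermediate (not isolated)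
6 | 2-[5,7-dihydroxy-2-(4-methoxyphenyl)-4-oxo-4H-chromen-3-yl]acetic acid | OC(=O)Cc1c(-c2ccc(OC)cc2)oc2cc(O)cc(O)c2c1=O | intermediate
7 | 4-methoxybenzaldehyde | COc1ccc(C=O)cc1 | starting material
8 | (E)-2-[5,7-diacetoxy-2-(4-methoxyphenyl)-4-oxo-4H-chromen-3-yl]-3-(4-methoxyphenyl)prop-2-enoic acid | OC(=O)/C(=C/c1ccc(OC)cc1)c1c(-c2ccc(OC)cc2)oc2cc(OC(C)=O)cc(OC(C)=O)c2c1=O | intermediate (not isolated)
9 | (E)-2-[5,7-dihydroxy-2-(4-methoxyphenyl)-4-oxo-4H-chromen-3-yl]-3-(4-methoxyphenyl)prop-2-enoic acid | OC(=O)/C(=C/c1ccc(OC)cc1)c1c(-c2ccc(OC)cc2)oc2cc(O)cc(O)c2c1=O | intermediate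
10 | methyl (E)-2-[5-hydroxy-7-methoxy-2-(4-methoxyphenyl)-4-oxo-4H-chromen-3-yl]-3-(4-methoxyphenyl)prop-2-enoate | COC(=O)/C(=C/c1ccc(OC)cc1)c1c(-c2ccc(OC)cc2)oc2cc(OC)cc(O)c2c1=O | intermediate
11 | methyl (E)-2-[5-(benzyloxy)-7-methoxy-2-(4-methoxyphenyl)-4-oxo-4H-chromen-3-yl]-3-(4-methoxyphenyl)prop-2-enoate | COC(=O)/C(=C/c1ccc(OC)cc1)c1c(-c2ccc(OC)cc2)oc2cc(OC)cc(OCc3ccccc3)c2c1=O | intermediate
12 | methyl acetoacetate | COC(=O)CC(C)=O | starting material
13 | N-methoxy-N-methylacetamide | CON(C)C(C)=O | starting material
14 | sodium lithium dianion of methyl acetoacetate | COC(=O)[CH-]C(=O)[CH2-].[Na+].[Li+] | intermediate (not isolated)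
15 | methyl 3,5-dioxohexanoate | COC(=O)CC(=O)CC(C)=O | intermediate
16 | trilithium trianion of methyl 3,5-dioxohexanoate | COC(=O)[CH-]C(=O)[CH-]C(=O)[CH2-].[Li+].[Li+].[Li+] | intermediate (not isolated)
17 | methyl (8E)-8-[5-(benzyloxy)-7-methoxy-2-(4-methoxyphenyl)-4-oxo-4H-chromen-3-yl]-9-(4-methoxyphenyl)-3,5,7-trioxonon-8-enoate | COC(=O)CC(=O)CC(=O)CC(=O)/C(=C/c1ccc(OC)cc1)c1c(-c2ccc(OC)cc2)oc2cc(OC)cc(OCc3ccccc3)c2c1=O | intermediate
18 | (E)-2-[5-(benzyloxy)-7-methoxy-2-(4-methoxyphenyl)-4-oxo-4H-chromen-3-yl]-3-(4-methoxyphenyl)-1-(2,4,6-trihydroxyphenyl)prop-2-en-1-one | O=C(/C(=C/c1ccc(OC)cc1)c1c(-c2ccc(OC)cc2)oc2cc(OC)cc(OCc3ccccc3)c2c1=O)c1c(O)cc(O)cc1O | intermediate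
19 | (2S,3R)-3-[5-(benzyloxy)-7-methoxy-2-(4-methoxyphenyl)-4-oxo-4H-chromen-3-yl]-5,7-dihydroxy-2-(4-methoxyphenyl)-2,3-dihydro-4H-chromen-4-one | COc1ccc([C@H]2Oc3cc(O)cc(O)c3C(=O)[C@@H]2c2c(-c3ccc(OC)cc3)oc3cc(OC)cc(OCc4ccccc4)c3c2=O)cc1 | intermediate
20 | (2S,3R)-3-[(2S,3S)-5-(benzyloxy)-7-methoxy-2-(4-methoxyphenyl)-4-oxo-3,4-dihydro-2H-chromen-3-yl]-5,7-dihydroxy-2-(4-methoxyphenyl)-2,3-dihydro-4H-chromen-4-one | COc1ccc([C@H]2Oc3cc(O)cc(O)c3C(=O)[C@@H]2[C@@H]2C(=O)c3c(OCc4ccccc4)cc(OC)cc3O[C@@H]2c2ccc(OC)cc2)cc1 | intermediate
21 | (2S,3R)-5,7-dihydroxy-3-[(2S,3S)-5-hydroxy-7-methoxy-2-(4-methoxyphenyl)-4-oxo-3,4-dihydro-2H-chromen-3-yl]-2-(4-methoxyphenyl)-2,3-dihydro-4H-chromen-4-one | COc1ccc([C@H]2Oc3cc(O)cc(O)c3C(=O)[C@@H]2[C@@H]2C(=O)c3c(O)cc(OC)cc3O[C@@H]2c2ccc(OC)cc2)cc1 | target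

## Step count and least certain steps

Total: 11 steps. Longest linear sequence: 10 steps (1 to 21 through steps 1–5 and 7–11); step 6 is a one-step side branch.

**Step 10 (proposed new method).** The likely failures are no turnover at a tetrasubstituted, donor-substituted double bond flanked by two bulky groups, delivery to the wrong face if ligand and the C3 centre are mismatched, and reduction of C4''=O if the conditions are forced. The fallback gives up ligand control and uses known heterogeneous chemistry. Starting from 19, hydrogenation over Pd/C in EtOAc under a few bar of H2 first cleaves the benzyl ether to (2S,3R)-5,7-dihydroxy-3-[5-hydroxy-7-methoxy-2-(4-methoxyphenyl)-4-oxo-4H-chromen-3-yl]-2-(4-methoxyphenyl)-2,3-dihydro-4H-chromen-4-one F1. It then saturates C2''=C3'' by syn addition from either face, giving 21 together with its (2''R,3''R) diastereomer F2. Chromatographic separation returns the route at 21 and makes step 11 unnecessary.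

**Step 8 (key step).** The likely failures are cyclisation in the aldol mode to a resorcylate, O-cyclisation to a pyrone, conjugate addition of C4 to C9, and closure of the chalcone to the racemic flavanone during work-up. In the fallback ring A is brought in ready-made:
- 11 is saponified with LiOH to the acid (E)-2-[5-(benzyloxy)-7-methoxy-2-(4-methoxyphenyl)-4-oxo-4H-chromen-3-yl]-3-(4-methoxyphenyl)prop-2-enoic acid F3, which oxalyl chloride converts into the acid chloride F4.
- 1 is protected with chloromethyl methyl ether and i-Pr2NEt as 1,3,5-tris(methoxymethoxy)benzene F5 and lithiated with n-BuLi between two acetal groups.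
- The aryllithium is acylated by F4 at −78 °C to the 2,4,6-tris(methoxymethoxy)phenyl ketone F6.
- Brief treatment with HCl in CH3OH removes the three acetals and returns the route at 18.

**Step 7.** The likely failures are slow acyl transfer to the hindered ester carbonyl, competing conjugate addition to C9 or attack on the chromone, and premature cyclisation of 17 during work-up. The fallback replaces the ester by a more reactive acyl donor and the trianion by a masked one. Acid chloride F4 (from 11 through F3, as above) acylates the dilithium dianion of 2,2-dimethyl-6-(2-oxopropyl)-4H-1,3-dioxin-4-one F7 (LiN(i-Pr)2, THF, −78 °C), a keto-dioxinone made by acetylating the lithium dienolate of commercial 2,2,6-trimethyl-4H-1,3-dioxin-4-one. The product is the diketo-dioxinone F8. Heating F8 in toluene with CH3OH releases the acylketene, which is trapped as the methyl ester, and returns the route at 17.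

**Step 9.** The likely failures are low enantioselectivity, because the uncatalysed closure of a chalcone with two ortho hydroxyls is fast, and erosion of C2 by reversible ring opening while C3 equilibrates. The fallback is resolution in place of asymmetric catalysis. 18 is closed with NaOAc in CH3OH to the racemic trans compound, that is 19 together with its (2R,3S) enantiomer F9. The enantiomers are separated by preparative chromatography on a cellulose tris(3,5-dimethylphenylcarbamate) phase. F9 is recycled by base-induced ring opening and re-closure, and the route is rejoined at 19.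

## Further compounds

F1 | step 10 | (2S,3R)-5,7-dihydroxy-3-[5-hydroxy-7-methoxy-2-(4-methoxyphenyl)-4-oxo-4H-chromen-3-yl]-2-(4-methoxyphenyl)-2,3-dihydro-4H-chromen-4-one | COc1ccc([C@H]2Oc3cc(O)cc(O)c3C(=O)[C@@H]2c2c(-c3ccc(OC)cc3)oc3cc(OC)cc(O)c3c2=O)cc1
F2 | step 10 | (2S,3R)-5,7-dihydroxy-3-[(2R,3R)-5-hydroxy-7-methoxy-2-(4-methoxyphenyl)-4-oxo-3,4-dihydro-2H-chromen-3-yl]-2-(4-methoxyphenyl)-2,3-dihydro-4H-chromen-4-one | COc1ccc([C@H]2Oc3cc(O)cc(O)c3C(=O)[C@@H]2[C@H]2C(=O)c3c(O)cc(OC)cc3O[C@H]2c2ccc(OC)cc2)cc1
F3 | step 8 | (E)-2-[5-(benzyloxy)-7-methoxy-2-(4-methoxyphenyl)-4-oxo-4H-chromen-3-yl]-3-(4-methoxyphenyl)prop-2-enoic acid | OC(=O)/C(=C/c1ccc(OC)cc1)c1c(-c2ccc(OC)cc2)oc2cc(OC)cc(OCc3ccccc3)c2c1=O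
F4 | step 8 | (E)-2-[5-(benzyloxy)-7-methoxy-2-(4-methoxyphenyl)-4-oxo-4H-chromen-3-yl]-3-(4-methoxyphenyl)prop-2-enoyl chloride | ClC(=O)/C(=C/c1ccc(OC)cc1)c1c(-c2ccc(OC)cc2)oc2cc(OC)cc(OCc3ccccc3)c2c1=O
F5 | step 8 | 1,3,5-tris(methoxymethoxy)benzene | COCOc1cc(OCOC)cc(OCOC)c1
F6 | step 8 | (E)-2-[5-(benzyloxy)-7-methoxy-2-(4-methoxyphenyl)-4-oxo-4H-chromen-3-yl]-3-(4-methoxyphenyl)-1-[2,4,6-tris(methoxymethoxy)phenyl]prop-2-en-1-one | COCOc1cc(OCOC)c(C(=O)/C(=C/c2ccc(OC)cc2)c2c(-c3ccc(OC)cc3)oc3cc(OC)cc(OCc4ccccc4)c3c2=O)c(OCOC)c1
F7 | step 7 | 2,2-dimethyl-6-(2-oxopropyl)-4H-1,3-dioxin-4-one | CC(=O)CC1=CC(=O)OC(C)(C)O1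
F8 | step 7 | 6-{(E)-5-[5-(benzyloxy)-7-methoxy-2-(4-methoxyphenyl)-4-oxo-4H-chromen-3-yl]-6-(4-methoxyphenyl)-2,4-dioxohex-5-en-1-yl}-2,2-dimethyl-4H-1,3-dioxin-4-one | CC1(C)OC(=O)C=C(CC(=O)CC(=O)/C(=C/c2ccc(OC)cc2)c2c(-c3ccc(OC)cc3)oc3cc(OC)cc(OCc4ccccc4)c3c2=O)O1
F9 | step 9 | (2R,3S)-3-[5-(benzyloxy)-7-methoxy-2-(4-methoxyphenyl)-4-oxo-4H-chromen-3-yl]-5,7-dihydroxy-2-(4-methoxyphenyl)-2,3-dihydro-4H-chromen-4-one | COc1ccc([C@@H]2Oc3cc(O)cc(O)c3C(=O)[C@H]2c2c(-c3ccc(OC)cc3)oc3cc(OC)cc(OCc4ccccc4)c3c2=O)cc1
A1 | alternative 1 | 3,5-bis(benzyloxy)-2-(dimethoxymethyl)phenol | COC(OC)c1c(O)cc(OCc2ccccc2)cc1OCc1ccccc1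
A2 | alternative 1 | (2S,3S)-5-(benzyloxy)-7-methoxy-2-(4-methoxyphenyl)-3-[(E)-2-(4-methoxyphenyl)ethenyl]-2,3-dihydro-4H-chromen-4-one | COc1ccc(/C=C/[C@@H]2C(=O)c3c(OCc4ccccc4)cc(OC)cc3O[C@@H]2c2ccc(OC)cc2)cc1
A3 | alternative 1 | 5,7,5''-tri-O-benzyl 4-methoxyflavan (unit 1) joined at C3 to the cis-flavanone unit 2 | COc1ccc([C@H]2Oc3cc(OCc4ccccc4)cc(OCc4ccccc4)c3[C@@H](OC)[C@@H]2[C@@H]2C(=O)c3c(OCc4ccccc4)cc(OC)cc3O[C@@H]2c2ccc(OC)cc2)cc1
A4 | alternative 2 | (2S,3R)-5,7-bis(benzyloxy)-3-[(2S,3S)-5-bromo-2-(4-methoxyphenyl)-4-oxo-3,4-dihydro-2H-pyran-3-yl]-2-(4-methoxyphenyl)-2,3-dihydro-4H-chromen-4-one | COc1ccc([C@H]2Oc3cc(OCc4ccccc4)cc(OCc4ccccc4)c3C(=O)[C@@H]2[C@@H]2C(=O)C(Br)=CO[C@@H]2c2ccc(OC)cc2)cc1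
A5 | alternative 2 | 1,3-dimethoxy-1-(trimethylsilyloxy)buta-1,3-diene | COC(=C)C=C(OC)O[Si](C)(C)C
A6 | alternative 2 | 5,7-di-O-benzyl ether of 21 with free 5''-hydroxyl | COc1ccc([C@H]2Oc3cc(OCc4ccccc4)cc(OCc4ccccc4)c3C(=O)[C@@H]2[C@@H]2C(=O)c3c(O)cc(OC)cc3O[C@@H]2c2ccc(OC)cc2)cc1
A7 | alternative 3 | (2S,3R)-5,7-bis(benzyloxy)-3-[(2S,3S)-1-(2-benzyloxy-6-fluoro-4-methoxyphenyl)-3-hydroxy-3-(4-methoxyphenyl)-1-oxopropan-2-yl]-2-(4-methoxyphenyl)-2,3-dihydro-4H-chromen-4-one | COc1ccc([C@H]2Oc3cc(OCc4ccccc4)cc(OCc4ccccc4)c3C(=O)[C@@H]2[C@H](C(=O)c2c(F)cc(OC)cc2OCc2ccccc2)[C@H](O)c2ccc(OC)cc2)cc1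
A8 | alternative 3 | 5,7,5''-tri-O-benzyl ether of 21 | COc1ccc([C@H]2Oc3cc(OCc4ccccc4)cc(OCc4ccccc4)c3C(=O)[C@@H]2[C@@H]2C(=O)c3c(OCc4ccccc4)cc(OC)cc3O[C@@H]2c2ccc(OC)cc2)cc1
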